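## Retrosynthetic overview

1. Sideroxylonal A comes from four-fold Rieche formylation and then five-fold O-demethylation of a pentamethoxy 2-aryl-chroman core.
2. The C2–aryl bond is cut last: 1,3,5-trimethoxybenzene adds (Friedel–Crafts) to the cyclic oxocarbenium ion of a (3R,4S)-2-chromanol, trans to the C3 isopropyl group.
3. The 2-chromanol comes from a one-carbon ring contraction (loss of the lactone carbonyl carbon) of a cis-4,5-disubstituted 1-benzoxepin-2-one.
4. Key disconnection C3–C4: a carbene-catalysed [4+3] annulation in which the β-carbon of (E)-4-methylpent-2-enal reacts as a homoenolate with the methide carbon of an o-quinone methide, joining two normally electrophilic carbons and setting both stereocentres.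
5. The o-quinone methide precursor (a benzylic sulfone) comes from 2-hydroxy-4,6-dimethoxybenzaldehyde and iBuMgBr. Ring order: both benzene rings are bought, the seven-membered lactone is formed first, it is contracted to the pyran ring, and the pendant aryl ring is attached last.

Assumption: the target SMILES is read as (2R,3R,4S), i.e. 2-aryl/3-isopropyl trans and 3-isopropyl/4-isobutyl cis; the facial sense of the chosen catalyst antipode is assigned by analogy, and its mirror image (also commercial) is used if the first annulation shows the opposite sense.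

## Route

Step 1
Reactants: 1 2-hydroxy-4,6-dimethoxybenzaldehyde; 2 isobutylmagnesium bromide
Product: 3 2-(1-hydroxy-3-methylbutyl)-3,5-dimethoxyphenol (racemic)
Conditions: iBuMgBr (2.5 equiv), THF, 0 °C to rt; pH 7 phosphate buffer
Reagents that add atoms: isobutylmagnesium bromide, CC(C)C[Mg]Br
Why: Grignard 1,2-addition to the aldehyde after in situ deprotonation of the phenol (hence more than two equivalents); the new carbinol centre is racemic and is erased when the o-quinone methide is formed.

Step 2
Reactants: 3 2-(1-hydroxy-3-methylbutyl)-3,5-dimethoxyphenol; 4 sodium 4-methylbenzenesulfinate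
Product: 5 3,5-dimethoxy-2-[3-methyl-1-(4-methylbenzenesulfonyl)butyl]phenol (racemic)
Conditions: TolSO2Na (1.5 equiv), HCO2H/H2O 1:1, rt
Reagents that add atoms: sodium 4-methylbenzenesulfinate, Cc1ccc(cc1)S(=O)[O-].[Na+]
Why: Acid-promoted SN1 substitution: the electron-rich o-hydroxybenzyl alcohol ionises (benzylic cation/o-quinone methide) and is trapped on sulfur by sulfinate, giving a bench-stable o-quinone methide precursor whose racemic centre is erased in step 3.

Step 3
Reactants: 5 3,5-dimethoxy-2-[3-methyl-1-(4-methylbenzenesulfonyl)butyl]phenol; 6 (E)-4-methylpent-2-enal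
Product: 8 (4R,5S)-6,8-dimethoxy-5-(2-methylpropyl)-4-(propan-2-yl)-4,5-dihydro-1-benzoxepin-2(3H)-one, via o-quinone methide 7 (not isolated)
Conditions: (5aR,10bS)-2-mesityl-5a,10b-dihydro-4H,6H-indeno[2,1-b][1,2,4]triazolo[4,3-d][1,4]oxazin-2-ium chloride (C21H22ClN3O, 15 mol %), Cs2CO3 (1.3 equiv), 4 Å MS, toluene, 0 °C to rt, 6 (2 equiv) added over 4 h
Reagents that add atoms: (E)-4-methylpent-2-enal, CC(C)/C=C/C=O
Why: NHC-catalysed homoenolate [4+3] annulation: base-induced loss of sulfinate from 5 gives planar 7, the Breslow intermediate of 6 attacks its methide carbon through the enal β-carbon, and the phenoxide then acylates on the acyl azolium to close the lactone; the aminoindanol backbone blocks one face of the homoenolate and a compact endo-type transition state places isopropyl and isobutyl cis, so C4 (R) and C5 (S) are both set by the catalyst from achiral 7.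

Step 4
Reactants: 8 (4R,5S)-6,8-dimethoxy-5-(2-methylpropyl)-4-(propan-2-yl)-4,5-dihydro-1-benzoxepin-2(3H)-one
Product: 11 (3R,4S)-5,7-dimethoxy-4-(2-methylpropyl)-3-(propan-2-yl)-3,4-dihydro-2H-chromen-2-ol (anomer mixture), via silyl ketene acetal 9 (not isolated), via aldehyde silyl carbonate 10 (not isolated)
Conditions: LiN(iPr)2 (1.2 equiv), Me3SiCl (1.5 equiv), THF, −78 °C; solvent switch to CH2Cl2; O3 (1.0 equiv, titrated CH2Cl2 solution), −78 °C; Me2S; pH 7 buffer, rt
Reagents that add atoms: ozone, [O-][O+]=O
Why: Proposed new method: kinetic O-silylation gives cyclic ketene silyl acetal 9, whose very electron-rich C=C is cleaved by one equivalent of ozone faster than the arene, so the former α-carbon becomes the aldehyde of 10 while the former carbonyl carbon becomes an aryl silyl carbonate that hydrolyses and decarboxylates to the free phenol, which closes on the aldehyde as the six-membered lactol (net one-carbon ring contraction under neutral conditions, so the α-stereocentre C3 is not enolised); the closest known reaction type is the ozonolytic cleavage of silyl enol ethers and ketene silyl acetals to nor-carbonyl compounds.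

Step 5
Reactants: 11 (3R,4S)-5,7-dimethoxy-4-(2-methylpropyl)-3-(propan-2-yl)-3,4-dihydro-2H-chromen-2-ol; 12 1,3,5-trimethoxybenzene
Product: 13 (2R,3R,4S)-5,7-dimethoxy-4-(2-methylpropyl)-3-(propan-2-yl)-2-(2,4,6-trimethoxyphenyl)-3,4-dihydro-2H-chromene
Conditions: 12 (1.05 equiv), BF3·OEt2 (0.3 equiv), 4 Å MS, CH2Cl2, −40 °C
Reagents that add atoms: 1,3,5-trimethoxybenzene, COc1cc(OC)cc(OC)c1
Why: Friedel–Crafts C-arylation of a cyclic oxocarbenium ion (C-aryl glycosylation type): the arene adds to C2 on the face opposite the cis-disposed C3 isopropyl and C4 isobutyl groups to give the 2,3-trans (2R) isomer, which is also the thermodynamic one (equatorial aryl) should the benzylic C2–O bond re-ionise; low temperature and one equivalent of arene limit C3 enolisation and double arylation.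

Step 6
Reactants: 13 (2R,3R,4S)-5,7-dimethoxy-4-(2-methylpropyl)-3-(propan-2-yl)-2-(2,4,6-trimethoxyphenyl)-3,4-dihydro-2H-chromene
Product: 14 (2R,3R,4S)-2-(3,5-diformyl-2,4,6-trimethoxyphenyl)-5,7-dimethoxy-4-(2-methylpropyl)-3-(propan-2-yl)-3,4-dihydro-2H-chromene-6,8-dicarbaldehyde
Conditions: Cl2CHOMe (12 equiv), TiCl4 (12 equiv), CH2Cl2, −78 °C to rt (substrate added to the premixed reagent); ice/1 M HCl
Reagents that add atoms: dichloromethyl methyl ether, ClC(Cl)OC; water, O
Why: Rieche formylation (electrophilic aromatic substitution by the TiCl4-activated chloro(methoxy)carbenium ion): each ring carries three oxygen donors, so its two free positions, each flanked by two oxygen substituents, are formylated in turn, and the first formyl group on the pendant ring shuts down ionisation of the C2–O bond; no stereocentre is touched.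

Step 7
Reactants: 14 (2R,3R,4S)-2-(3,5-diformyl-2,4,6-trimethoxyphenyl)-5,7-dimethoxy-4-(2-methylpropyl)-3-(propan-2-yl)-3,4-dihydro-2H-chromene-6,8-dicarbaldehyde
Product: 15 sideroxylonal A
Conditions: BBr3 (12 equiv), CH2Cl2, −78 to 0 °C; H2O
Reagents that add atoms: none
Why: Lewis-acid O-demethylation: every methoxy group is ortho to a formyl group, so chelation-assisted cleavage is fast, while the secondary benzylic C2–O ether now sits on an electron-poor aryl ring and does not ionise; the stereocentres are untouched.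

## Compound list

1 | 2-hydroxy-4,6-dimethoxybenzaldehyde | O=Cc1c(O)cc(OC)cc1OC | starting material
2 | isobutylmagnesium bromide | CC(C)C[Mg]Br | starting material
3 | 2-(1-hydroxy-3-methylbutyl)-3,5-dimethoxyphenol (racemic) | CC(C)CC(O)c1c(O)cc(OC)cc1OC | intermediate
4 | sodium 4-methylbenzenesulfinate | Cc1ccc(cc1)S(=O)[O-].[Na+] | starting material
5 | 3,5-dimethoxy-2-[3-methyl-1-(4-methylbenzenesulfonyl)butyl]phenol (racemic) | CC(C)CC(c1c(O)cc(OC)cc1OC)S(=O)(=O)c1ccc(C)cc1 | intermediate
6 | (E)-4-methylpent-2-enal | CC(C)/C=C/C=O | starting material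
7 | (Z)-3,5-dimethoxy-6-(3-methylbutylidene)cyclohexa-2,4-dien-1-one (o-quinone methide, alkyl chain syn to C=O) | CC(C)C/C=C1\C(=O)C=C(OC)C=C1OC | intermediate
8 | (4R,5S)-6,8-dimethoxy-5-(2-methylpropyl)-4-(propan-2-yl)-4,5-dihydro-1-benzoxepin-2(3H)-one (cis) | CC(C)C[C@@H]1c2c(OC)cc(OC)cc2OC(=O)C[C@@H]1C(C)C | intermediate
9 | [(4R,5S)-6,8-dimethoxy-5-(2-methylpropyl)-4-(propan-2-yl)-4,5-dihydro-1-benzoxepin-2-yl]oxy(trimethyl)silane | CC(C)C[C@@H]1c2c(OC)cc(OC)cc2OC(O[Si](C)(C)C)=C[C@@H]1C(C)C | intermediate
10 | (2R,3S)-3-[2,4-dimethoxy-6-(trimethylsilyloxycarbonyloxy)phenyl]-5-methyl-2-(propan-2-yl)hexanal | CC(C)C[C@@H]([C@@H](C(C)C)C=O)c1c(OC)cc(OC)cc1OC(=O)O[Si](C)(C)C | intermediate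
11 | (3R,4S)-5,7-dimethoxy-4-(2-methylpropyl)-3-(propan-2-yl)-3,4-dihydro-2H-chromen-2-ol (anomer mixture) | CC(C)C[C@@H]1c2c(OC)cc(OC)cc2OC(O)[C@@H]1C(C)C | intermediate
12 | 1,3,5-trimethoxybenzene | COc1cc(OC)cc(OC)c1 | starting material
13 | (2R,3R,4S)-5,7-dimethoxy-4-(2-methylpropyl)-3-(propan-2-yl)-2-(2,4,6-trimethoxyphenyl)-3,4-dihydro-2H-chromene | CC(C)C[C@@H]1c2c(OC)cc(OC)cc2O[C@@H](c2c(OC)cc(OC)cc2OC)[C@@H]1C(C)C | intermediate
14 | (2R,3R,4S)-2-(3,5-diformyl-2,4,6-trimethoxyphenyl)-5,7-dimethoxy-4-(2-methylpropyl)-3-(propan-2-yl)-3,4-dihydro-2H-chromene-6,8-dicarbaldehyde | CC(C)C[C@@H]1c2c(OC)c(C=O)c(OC)c(C=O)c2O[C@@H](c2c(OC)c(C=O)c(OC)c(C=O)c2OC)[C@@H]1C(C)C | intermediate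
15 | sideroxylonal A, (2R,3R,4S) | CC(C)C[C@@H]1c2c(O)c(C=O)c(O)c(C=O)c2O[C@@H](c2c(O)c(C=O)c(O)c(C=O)c2O)[C@@H]1C(C)C | target

## Step count and risks

Total step count: 7. Longest linear sequence: 7 steps (1 to 15).

The three steps most likely to fail are steps 3, 4 and 6.

Step 3 is the weakest. It joins two hindered secondary carbons, the alkyl o-quinone methide can tautomerise to the styrene, and β-protonation of the homoenolate can divert the system to a [4+2] enolate pathway. The cis selectivity and the enantioselectivity are expected by analogy and are not proven for this substrate pair. The fallback sets out from 5 and returns at 11, replacing the homoenolate with an azolium enolate so that no ring contraction is needed. 3-Methylbutanal is α-chlorinated (N-chlorosuccinimide, catalytic L-proline, CH2Cl2) to 2-chloro-3-methylbutanal F1. With the (5aS,10bR)-triazolium chloride C21H22ClN3O (the antipode of that in step 3) and Cs2CO3, F1 loses chloride to give the azolium enolate, which adds endo to 7 (released from 5) to give cis-lactone (3R,4S)-5,7-dimethoxy-4-(2-methylpropyl)-3-(propan-2-yl)-3,4-dihydro-2H-chromen-2-one F2. Reduction with iBu2AlH in CH2Cl2 at −78 °C gives lactol 11.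

Step 4 can fail through ozone attack on the dimethoxyaryl ring or through incomplete silylation. The fallback sets out from 8 and returns at 11 by a classical three-operation degradation. The lactone enolate (KN(SiMe3)2, THF, −78 °C) is hydroxylated with 2-(phenylsulfonyl)-3-phenyloxaziridine to (4R,5S)-3-hydroxy-6,8-dimethoxy-5-(2-methylpropyl)-4-(propan-2-yl)-4,5-dihydro-1-benzoxepin-2(3H)-one F3. LiAlH4 opens it to (3R,4S)-4-(2-hydroxy-4,6-dimethoxyphenyl)-6-methyl-3-(propan-2-yl)heptane-1,2-diol F4. NaIO4 (1.05 equiv, THF/H2O, 0 °C) cleaves the glycol; the resulting hydroxy aldehyde closes to lactol 11.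

Step 6 can fail because excess TiCl4 may open the acid-labile 2-aryl-chroman ether before the pendant ring is deactivated, and the fourth formylation may stall. The fallback sets out from 13 and returns at 15 by reversing the order of the last two operations. BBr3 in CH2Cl2 (−78 to 0 °C; any ring-opened benzylic bromide re-closes to the trans chroman on aqueous work-up) gives (2R,3R,4S)-4-(2-methylpropyl)-3-(propan-2-yl)-2-(2,4,6-trihydroxyphenyl)-3,4-dihydro-2H-chromene-5,7-diol F5. Vilsmeier–Haack formylation of the two free phloroglucinol rings (POCl3, DMF, ethyl acetate, rt; then H2O), the standard route to diformylphloroglucinols, then gives 15.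

## Further compounds

F1 | step 3 | 2-chloro-3-methylbutanal (racemic) | CC(C)C(Cl)C=O
F2 | step 3 | (3R,4S)-5,7-dimethoxy-4-(2-methylpropyl)-3-(propan-2-yl)-3,4-dihydro-2H-chromen-2-one | CC(C)C[C@@H]1c2c(OC)cc(OC)cc2OC(=O)[C@@H]1C(C)C
F3 | step 4 | (4R,5S)-3-hydroxy-6,8-dimethoxy-5-(2-methylpropyl)-4-(propan-2-yl)-4,5-dihydro-1-benzoxepin-2(3H)-one (C3 epimer mixture) | CC(C)C[C@@H]1c2c(OC)cc(OC)cc2OC(=O)C(O)[C@@H]1C(C)C
F4 | step 4 | (3R,4S)-4-(2-hydroxy-4,6-dimethoxyphenyl)-6-methyl-3-(propan-2-yl)heptane-1,2-diol (C2 epimer mixture) | CC(C)C[C@@H]([C@@H](C(C)C)C(O)CO)c1c(OC)cc(OC)cc1O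
F5 | step 6 | (2R,3R,4S)-4-(2-methylpropyl)-3-(propan-2-yl)-2-(2,4,6-trihydroxyphenyl)-3,4-dihydro-2H-chromene-5,7-diol | CC(C)C[C@@H]1c2c(O)cc(O)cc2O[C@@H](c2c(O)cc(O)cc2O)[C@@H]1C(C)C
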